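**Plan**

- Ring A is numbered C1 (carbon bearing CH2O), C2 (aryloxy carbon), C3 (C–OH), C5 (C–OMe). The retrosynthesis cuts the palmitate C–O bond last, returns ring A to a cyclohexane-1,3-dione and cuts its C1–C2 and C4–C5 bonds, then cuts the O–CH2 bond of the resulting aryloxyacetone back to orcinol.
- Enabling feature: ring A has its oxygens on C3 and C5 in a 1,3-relationship, an ester-level carbon on C1 and the ether oxygen on C2. That is the pattern of a 2-aryloxy-3,5-dioxocyclohexane-1-carboxylate, which an aryloxyacetone (C2, C3, C4) and a fumarate (C1, C6, C5 and the ester carbon) deliver in one operation.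
- Forward: ring B is bought as orcinol, monobenzylated and O-alkylated with chloroacetone. Ring A is then built onto the ether oxygen by the annulation, its C5 carbonyl is turned into the methyl enol ether while the ring is still saturated, and the ring is dehydrogenated to the arene.
- End game: debenzylation, reduction of the ester, and enzymatic palmitoylation of the only aliphatic hydroxyl.
- Stereochemistry: the target has no stereocentre. The two centres created in the annulation (C1, C2) are uncontrolled and disappear on aromatization.

Key step: step 3

Remark: vinyl palmitate is taken as the commercial acyl donor (it is also available in one operation from palmitic acid and vinyl acetate).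

**Route**

Step 1
Reactants: 1 orcinol (5-methylbenzene-1,3-diol)
Product: 2 3-(benzyloxy)-5-methylphenol
Conditions: BnBr (0.35 equiv), K2CO3, acetone, reflux; excess 1 recovered
Reagents that add atoms: benzyl bromide, BrCc1ccccc1
Why: Williamson etherification of a symmetric diphenol, in which an excess of orcinol should hold the reaction at the monoether, the unreacted diol being removed by aqueous extraction.

Step 2
Reactants: 2 3-(benzyloxy)-5-methylphenol; 3 chloroacetone
Product: 4 1-[3-(benzyloxy)-5-methylphenoxy]propan-2-one
Conditions: K2CO3, KI (cat.), acetone, reflux
Reagents that add atoms: none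
Why: Williamson etherification of the remaining phenoxide with an α-halo ketone, accelerated by in situ halide exchange to iodoacetone, is the standard way to aryloxyacetones.

Step 3
Reactants: 4 1-[3-(benzyloxy)-5-methylphenoxy]propan-2-one; 5 dimethyl fumarate
Product: 7 methyl 2-[3-(benzyloxy)-5-methylphenoxy]-3,5-dioxocyclohexane-1-carboxylate, via Michael adduct 6 (not isolated)
Conditions: NaOMe (2.2 equiv), MeOH–THF, 0 °C, slow addition of 5, then 60 °C; 1 M HCl, 0 °C
Reagents that add atoms: none
Why: Methoxide reversibly forms the enolate at the aryloxy-bearing carbon of 4, which adds to fumarate 5 in a Michael reaction (C1–C2 bond) to give adduct 6; after proton transfer the methyl-ketone enolate attacks the ester at the end of the CH2 arm, not the one on C1, and expels methoxide (C4–C5 bond). The closest known reaction is the consecutive Michael–Claisen annulation of acetone derivatives with α,β-unsaturated esters, including the acetone-plus-maleate or -fumarate route to 3,5-dioxocyclohexanecarboxylates. Ring A closes in a 6-(enolendo)-exo-trig mode, and the closure is pulled forward by deprotonation of the dione to its sodium enolate, which also protects the product from further enolate chemistry until the acidic quench. The two new stereocentres at C1 and C2 arise without control, should settle under the equilibrating alkoxide mainly as the trans isomer, and are of no consequence because step 5 removes them. Two selectivities are needed: Michael addition through the aryloxy carbon and not the methyl group, which the acidifying oxygen substituent should secure, and Claisen attack on the distal ester, which is secured because closure onto the proximal ester would be a disfavoured 5-(enolendo)-exo-trig process leading to a strained cyclopentanedione.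

Step 4
Reactants: 7 methyl 2-[3-(benzyloxy)-5-methylphenoxy]-3,5-dioxocyclohexane-1-carboxylate
Product: 8 methyl 2-[3-(benzyloxy)-5-methylphenoxy]-5-methoxy-3-oxocyclohex-4-ene-1-carboxylate
Conditions: MeOH, p-TsOH·H2O (cat.), 3 Å MS, rt
Reagents that add atoms: methanol, CO
Why: Acid-catalysed enol etherification (vinylogous Fischer esterification) of a cyclic 1,3-dione, in which methanol should attack the C5 carbonyl flanked only by methylene groups in preference to the C3 carbonyl next to the aryloxy-substituted C2, as is usual for 4-substituted cyclohexane-1,3-diones; the methyl ester is unaffected in methanol.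

Step 5
Reactants: 8 methyl 2-[3-(benzyloxy)-5-methylphenoxy]-5-methoxy-3-oxocyclohex-4-ene-1-carboxylate
Product: 9 methyl 2-[3-(benzyloxy)-5-methylphenoxy]-3-hydroxy-5-methoxybenzoate
Conditions: DDQ (1.2 equiv), 1,4-dioxane, 90 °C, dark
Reagents that add atoms: none
Why: Quinone dehydrogenation of a 3-alkoxycyclohexenone to a phenol, in which DDQ abstracts hydride from the dienol tautomer and loss of the C1 proton completes the arene, fixing C3 as the free hydroxyl and C5 as the methyl ether and erasing both stereocentres; a plain benzyl ether should tolerate DDQ in the dark.

Step 6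
Reactants: 9 methyl 2-[3-(benzyloxy)-5-methylphenoxy]-3-hydroxy-5-methoxybenzoate
Product: 10 methyl 3-hydroxy-2-(3-hydroxy-5-methylphenoxy)-5-methoxybenzoate
Conditions: H2 (1 atm), 10% Pd/C, EtOAc–MeOH, rt
Reagents that add atoms: none
Why: Catalytic hydrogenolysis of the benzyl aryl ether, to which the methyl ester, the diaryl ether and the methyl ether are inert; placing it before the reduction keeps the later benzylic alcohol away from the hydrogenation catalyst.

Step 7
Reactants: 10 methyl 3-hydroxy-2-(3-hydroxy-5-methylphenoxy)-5-methoxybenzoate
Product: 11 3-(hydroxymethyl)-2-(3-hydroxy-5-methylphenoxy)-5-methoxyphenol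
Conditions: LiAlH4 (excess), THF, 0 °C to 50 °C; 1 M HCl, 0 °C
Reagents that add atoms: none
Why: Hydride reduction of the benzoate ester to the primary alcohol with LiAlH4, used in excess because both phenols first consume hydride as aluminium phenoxides that the acidic work-up releases.

Step 8
Reactants: 11 3-(hydroxymethyl)-2-(3-hydroxy-5-methylphenoxy)-5-methoxyphenol; 12 vinyl palmitate
Product: 13 betaethrin H
Conditions: Novozym 435 (immobilised Candida antarctica lipase B), THF, 4 Å MS, 45 °C
Reagents that add atoms: none
Why: Lipase-catalysed irreversible transesterification, in which the enzyme acylates the primary benzylic hydroxyl and leaves both phenols untouched, while the vinyl alcohol released tautomerises to acetaldehyde so the ester cannot revert.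

**Compound list**

1 | orcinol (5-methylbenzene-1,3-diol) | Cc1cc(O)cc(O)c1 | starting material
2 | 3-(benzyloxy)-5-methylphenol | Cc1cc(O)cc(OCc2ccccc2)c1 | intermediate
3 | chloroacetone | CC(=O)CCl | starting material
4 | 1-[3-(benzyloxy)-5-methylphenoxy]propan-2-one | CC(=O)COc1cc(C)cc(OCc2ccccc2)c1 | intermediate
5 | dimethyl fumarate | COC(=O)/C=C/C(=O)OC | starting material
6 | dimethyl 2-{1-[3-(benzyloxy)-5-methylphenoxy]-2-oxopropyl}butanedioate (Michael adduct, racemic, both diastereomers, not isolated) | CC(=O)C(Oc1cc(C)cc(OCc2ccccc2)c1)C(CC(=O)OC)C(=O)OC | intermediate
7 | methyl 2-[3-(benzyloxy)-5-methylphenoxy]-3,5-dioxocyclohexane-1-carboxylate (racemic, mixture of diastereomers and enol forms) | COC(=O)C1CC(=O)CC(=O)C1Oc1cc(C)cc(OCc2ccccc2)c1 | intermediate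
8 | methyl 2-[3-(benzyloxy)-5-methylphenoxy]-5-methoxy-3-oxocyclohex-4-ene-1-carboxylate (ring A numbering of the target; racemic, mixture of diastereomers) | COC(=O)C1CC(OC)=CC(=O)C1Oc1cc(C)cc(OCc2ccccc2)c1 | intermediate
9 | methyl 2-[3-(benzyloxy)-5-methylphenoxy]-3-hydroxy-5-methoxybenzoate | COC(=O)c1cc(OC)cc(O)c1Oc1cc(C)cc(OCc2ccccc2)c1 | intermediate
10 | methyl 3-hydroxy-2-(3-hydroxy-5-methylphenoxy)-5-methoxybenzoate | COC(=O)c1cc(OC)cc(O)c1Oc1cc(C)cc(O)c1 | intermediate
11 | 3-(hydroxymethyl)-2-(3-hydroxy-5-methylphenoxy)-5-methoxyphenol | OCc1cc(OC)cc(O)c1Oc1cc(C)cc(O)c1 | intermediate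
12 | vinyl palmitate (ethenyl hexadecanoate) | CCCCCCCCCCCCCCCC(=O)OC=C | starting material
13 | betaethrin H, [3-hydroxy-2-(3-hydroxy-5-methylphenoxy)-5-methoxyphenyl]methyl hexadecanoate (achiral) | CCCCCCCCCCCCCCCC(=O)OCc1cc(OC)cc(O)c1Oc1cc(C)cc(O)c1 | target

**Count and risks**

Total steps: 8. Longest linear sequence: 8 steps, from orcinol 1 to 13.

Steps most likely to fail:

Step 3. Three processes could spoil the annulation:
- conjugate addition through the methyl-side enolate, which would place the aryloxy group between the two carbonyls;
- β-elimination of the aryloxide from the ester enolate at C1, which would expel ring B and let ring A aromatize without it;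
- oligomerization of the fumarate.

The fallback sets out from 4 and separates the two bond formations. Soft enolization (TMSOTf, Et3N, CH2Cl2, 0 °C) should give (Z)-1-[3-(benzyloxy)-5-methylphenoxy]-2-(trimethylsilyloxy)prop-1-ene F1, with the enol double bond on the oxygen-substituted side. A Mukaiyama–Michael addition of this enol ether to 5, mediated by TiCl4 in CH2Cl2 at −78 °C, should then give adduct 6 as an isolated compound, its regiochemistry fixed by the enol ether and no base present. Brief treatment of 6 with KOtBu in THF at 0 °C closes the ring by Claisen condensation, and the route is rejoined at 7.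

Step 4. Methanol may add to the C3 carbonyl as well as to C5, giving the wrong enol ether, and prolonged acid could provoke loss of the aryloxy group. The fallback sets out from 7 and postpones the differentiation of the two oxygens to the aromatic stage. The dione is dehydrogenated directly (DDQ, 1,4-dioxane, 90 °C) to methyl 2-[3-(benzyloxy)-5-methylphenoxy]-3,5-dihydroxybenzoate F2. One equivalent of MeI with K2CO3 in acetone should then methylate the 5-hydroxyl, which lies between two ring hydrogens, in preference to the 3-hydroxyl crowded by the neighbouring aryloxy group. This rejoins the route at 9 and makes step 5 unnecessary.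

Step 5. Hydride abstraction may be sluggish, DDQ may attack the benzyl ether or the electron-rich ring B, or elimination of the aryloxy group may compete with dehydrogenation. The fallback sets out from 8 and replaces the quinone by a palladium-mediated dehydrosilylation. Kinetic enolization at C2 (LiHMDS, TMSCl, THF, −78 °C) should give methyl 2-[3-(benzyloxy)-5-methylphenoxy]-5-methoxy-3-(trimethylsilyloxy)cyclohexa-2,4-diene-1-carboxylate F3. Saegusa–Ito oxidation with palladium diacetate in MeCN at rt then introduces the C1–C2 double bond by β-hydride elimination from C1, and the resulting dienone tautomerizes at once to the phenol, rejoining the route at 9.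

Further compounds
F1 | step 3 | (Z)-1-[3-(benzyloxy)-5-methylphenoxy]-2-(trimethylsilyloxy)prop-1-ene | C/C(O[Si](C)(C)C)=C/Oc1cc(C)cc(OCc2ccccc2)c1
F2 | step 4 | methyl 2-[3-(benzyloxy)-5-methylphenoxy]-3,5-dihydroxybenzoate | COC(=O)c1cc(O)cc(O)c1Oc1cc(C)cc(OCc2ccccc2)c1
F3 | step 5 | methyl 2-[3-(benzyloxy)-5-methylphenoxy]-5-methoxy-3-(trimethylsilyloxy)cyclohexa-2,4-diene-1-carboxylate (racemic) | COC(=O)C1CC(OC)=CC(O[Si](C)(C)C)=C1Oc1cc(C)cc(OCc2ccccc2)c1
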